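# Proposed total synthesis of CNP0183298.2 (6β-acetoxy-7α-hydroxylabda-8,13Z-dien-15-ol)

## Analysis of the target

Target 26 is a labdane, and labdane numbering is used throughout. Ring A is C1–C5 and C10, ring B is C5–C10, C18 and C19 are the methyls on C4, C20 is the methyl on C10, C17 is the methyl on C8, and C11–C16 form the side chain on C9. The decalin is trans-fused and carries a tetrasubstituted C8=C9 alkene; the side chain ends in a Z-configured trisubstituted allylic alcohol (C13=C14, C15–OH).

All four stereocentres lie in the bicycle: quaternary C10 (S, β-methyl), C5 (S, α-hydrogen), C6 (S, β-acetoxy, axial) and C7 (S, α-hydroxy, pseudoaxial and allylic). The oxygens on C6 and C7 are therefore trans-diaxial, and the oxygen on C6 is syn-axial to the β-methyl groups on C4 and C10.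

The sensitive points are:
- the C7 hydroxyl, which is allylic to an electron-rich tetrasubstituted alkene;
- the acetate, which must sit on the more hindered of two neighbouring secondary hydroxyls;
- the Z-allylic alcohol;
- any 6-keto intermediate, which is β,γ-unsaturated and can slide into conjugation.

The difficulty is to make quaternary C10 as a single enantiomer beside a tetrasubstituted alkene, and then to tell three hydroxyl groups apart. The strategy rests on one feature: C10 is a quaternary carbon next to C5, and C5 carries C6. If C4 of ring A is written as a carbonyl, then C10, C5 and C6 are the β-carbon, the α-carbon and the α-substituent of a cyclohexanone. That is the pattern left by a conjugate addition followed by trapping of the enolate.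

## Retrosynthetic reasoning

**Acetate and protecting groups (26 ⇐ 25 ⇐ 24 ⇐ 23).** The C6–O–acetyl bond is cut last but one. The hydroxyls on C7 and C15 are masked as silyl ethers in 25, so the final step only has to remove silicon under non-basic conditions. The free 6β-hydroxyl of 24 comes from diol 23 by silylating the more accessible allylic 7α-hydroxyl. The trans-diaxial geometry means neither acetyl nor silyl can migrate between O6 and O7, so the position of the acetate is fixed once it is installed.

**C7–O bond and C6 configuration (23 ⇐ 22 ⇐ 21).** Both ring B oxygens are traced back to the 6-ketone 21. Its C7 methylene is α to the carbonyl and allylic, so it is the only position that enolises readily, and oxygen can be put there from the open α-face to give ketol 22. Reduction of the C6 carbonyl from the same α-face then gives the 6β-alcohol. No other disconnection sets both centres from one functional group.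

**C12–C13 bond (21 ⇐ 16 + 19).** The side chain is cut between sp3 C12 and sp2 C13. The cut leaves a primary iodide on the bicycle (16) and a small vinyl iodide (19) in which the Z geometry is already fixed. An sp3–sp2 coupling through an organozinc transfers that geometry unchanged and tolerates the ketone. Cutting at C11–C12 or C9–C11 would need allylic metal species that can transpose. Fragment 19 goes back through iodo alcohol 18 to alkyne 17, where an anti hydrometalation defines the alkene.

**Functional group adjustment (16 ⇐ 15 ⇐ 14 ⇐ 13).** The iodide and the ketone come from diol 14: the primary hydroxyl is substituted first, then the secondary one is oxidised. Diol 14 is the doubly desilylated form of 13. The C6 oxygen in 13 is the oxygen introduced by the aldol, so its configuration is irrelevant.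

**Geminal methyls on C4 (13 ⇐ 12 ⇐ 11 ⇐ 10).** The C4–C18 and C4–C19 bonds are cut back to the C4 carbonyl of decalone 10, by way of the spirocyclopropane 12 and the methylidene compound 11. This is the price of the key step: C4 must be a carbonyl when C10 and C5 are made, and is converted to the quaternary dimethyl carbon only after ring B is closed. At that stage the only other alkene is the hindered tetrasubstituted one.

**Ring B (10 ⇐ 9).** The C8=C9 double bond is cut by ring-closing metathesis. Both carbons already carry their substituents as 1,1-disubstituted alkenes in 9, so the closure creates no stereocentre and needs no oxidation-state change. The two alkenes sit on adjacent, trans-disposed positions of ring A, which is what a trans-fused six-membered ring requires.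

**Key disconnection (9 ⇐ 8 ⇐ 6 + 3 + 5).** After the silyl group on O6 is removed, the C9–C10 and C5–C6 bonds are cut together. That leads to enone 6, the α-alkenylalane 3 and aldehyde 5. The forward reaction has to add the alkenyl group to the β-carbon of 6 enantioselectively, and then let the regiodefined aluminium enolate 7 add to 5 on the face opposite the new alkenyl group. No other pair of cuts makes quaternary C10, C5 and the whole carbon frame of both rings from three achiral pieces in one operation.

**Building blocks (3 ⇐ 2 ⇐ 1; 5 ⇐ 4).** Alane 3 comes from silyl ether 2 of alkynol 1 by an internal-selective hydroalumination. Aldehyde 5 comes from alcohol 4 by oxidation just before use.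

## Alternatives that were turned down

**Alternative 1: one-carbon ring expansion of a hydrindene.**
- Disconnection: the C7–C8 and C8–C9 bonds. C8 is removed from ring B to leave the trans-hydrindene A1 with a C7=C9 cyclopentene.
- Key step: carbene transfer places a CBr2 unit across C7=C9. Silver-assisted loss of bromide opens the cyclopropane in a disrotatory sense to a 2-bromoallyl cation, which the aqueous medium captures at C7 to give A2.
- For: the absolute configuration would come from an enantiopure chiral-pool hydrindane and would not depend on a catalytic step. The 6β-oxygen is already present, and the 7α-hydroxyl arrives in the key step trans to it, so the late ketone, hydroxylation and reduction sequence of the chosen route is not needed. On these two points this alternative is stronger.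
- Against: A1 must already contain the geminal methyls, the 6β-silyloxy group, quaternary C10 and the C9 side chain, so most of the work is moved in front of the key step. The carbene must add to a trisubstituted alkene beside a quaternary carbon. The cation can also be captured at tertiary C9. The C8 methyl then needs a cross-coupling at a hindered vinyl bromide. The silyl alkyne of A2 still has to be turned into a Z-trisubstituted allylic alcohol, which a syn carbometalation of a terminal alkyne does not give directly.
- Comparison: the chosen strategy reaches the complete bicyclic carbon frame in three steps from achiral commercial compounds and installs the Z-alkene as a preformed unit.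

**Alternative 2: dearomative allylic alkylation of a phenol.**
- Disconnection: the C1–C10 bond. Ring A is opened to the hexasubstituted phenol A3, which carries an allylic carbonate tether on C5.
- Key step: a zerovalent palladium catalyst with a chiral phosphine ionises the carbonate. The para carbon C10 of the phenoxide attacks the far allyl terminus C1, closing ring A and giving dienone A4.
- For: A4 contains every carbon of the target, including the Z side chain, and has oxygen on both C6 and C7. In carbon-skeleton convergence it is stronger than the chosen route.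
- Against: the nucleophilic carbon is fully substituted and flanked by two ortho substituents. The ring closure needs the anti form of the allyl complex to deliver a cis ring alkene. A3 itself is a hexasubstituted arene that is long to prepare. After the key step C5, C6 and C7 are all planar. They would have to be set by reducing an enol-ether double bond, a cross-conjugated ketone and a ring A alkene, in the presence of the C8=C9 and C13=C14 alkenes. The methyl ether on O6 would also have to be exchanged for acetate.
- Comparison: the chosen strategy sets C5 together with C10 and leaves only C6 and C7, both controlled by the rigid trans-decalin.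

**Alternative 3: asymmetric ynal Diels–Alder reaction.**
- Disconnection: the C7–C8 and C9–C10 bonds. Ring B is split into silyloxydiene A5 (C10=C5–C6=C7) and but-2-ynal A6.
- Key step: a chiral oxazaborolidinium Lewis acid activates A6. The cycloaddition gives the 1,4-cyclohexadiene A7, with C10 set, a silyl enol ether at C6, the C8=C9 alkene, and C11 as an aldehyde.
- For: the polarities are matched (nucleophilic C7 meets the β-carbon C8 of the ynal). The geminal methyls are present from the start, ring B closes in the same step that sets C10, and the C6 oxygen emerges at the ketone level. On these three points it is as strong as or stronger than the chosen route, which needs three steps for the C4 methyls and a separate hindered metathesis.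
- Against: the diene terminus C10 is fully substituted, and the s-cis conformer is strained by the C4 methyls, so a low-temperature catalysed cycloaddition with a β-substituted ynal is doubtful. The silyl enol ether is exposed to a strong Lewis acid. C5 must be set afterwards by protonation. C11 arrives as an aldehyde, although the target has a methylene there, so deoxygenation and an allylic sp3–sp3 coupling would be needed to attach C12–C16 without scrambling the alkenes.
- Comparison: its endgame from the 6-ketone would be the same as the one used here from ketone 21. The chosen strategy brings C11 and C12 in at the correct oxidation level and sets C5 in the key step.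

Key step: step 4

**Assumptions.**
- The enantiomer of the chiral carbene ligand is taken as the one that delivers the alkenyl group to the enone face giving (S)-C10. The other ligand enantiomer would give the antipodal series.
- Compounds 8–15 are drawn with the 6S (6α-oxygen) configuration expected from a closed aldol transition state. A 6-epimer would pass through the same steps and converge at ketone 16.

## Route

Step 1
Reactants: 1 but-3-yn-1-ol
Product: 2 (but-3-yn-1-yloxy)tri(propan-2-yl)silane
Conditions: i-Pr3SiCl, imidazole, CH2Cl2, 0 °C → rt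
Reagents that add atoms: chlorotri(propan-2-yl)silane, CC(C)[Si](Cl)(C(C)C)C(C)C
Why: Standard silylation of a primary alcohol. The triisopropylsilyl ether is chosen because it withstands Al–H and acetic acid and has no arene that platinum could hydrogenate in step 9.

Step 2
Reactants: 2 (but-3-yn-1-yloxy)tri(propan-2-yl)silane
Product: 3 bis(2-methylpropyl)[4-{[tri(propan-2-yl)silyl]oxy}but-1-en-2-yl]alumane (used as a THF solution)
Conditions: i-Bu2AlH (0.95 equiv), Ni(dppp)Cl2 (3 mol %), THF, 0 → 22 °C
Reagents that add atoms: diisobutylaluminium hydride, CC(C)C[AlH]CC(C)C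
Why: Nickel-catalysed hydroalumination with the bidentate phosphine complex places aluminium on the internal carbon of a terminal alkyne, giving the 1,1-disubstituted alkenylalane. The alkyne is kept in slight excess so that no Al–H remains to reduce the enone.

Step 3
Reactants: 4 3-methylbut-3-en-1-ol
Product: 5 3-methylbut-3-enal (used as a CH2Cl2 solution)
Conditions: Dess–Martin periodinane, NaHCO3, CH2Cl2, 0 °C; filtered and used at once
Reagents that add atoms: none
Why: Dess–Martin oxidation under bicarbonate buffer stops at the aldehyde and avoids the acid or base that would move the alkene into conjugation.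

Step 4
Reactants: 6 3-methylcyclohex-2-en-1-one; 3 bis(2-methylpropyl)[4-{[tri(propan-2-yl)silyl]oxy}but-1-en-2-yl]alumane; 5 3-methylbut-3-enal
Product: 8 (2S,3S)-2-[(1S)-1-hydroxy-3-methylbut-3-en-1-yl]-3-methyl-3-(4-{[tri(propan-2-yl)silyl]oxy}but-1-en-2-yl)cyclohexan-1-one, via aluminium enolate 7 (not isolated)
Conditions: Cu(OTf)2 (5 mol %), silver carbene complex Ag2L2 (2.5 mol %; L = chiral 4,5-diphenylimidazolin-2-ylidene with an N-(2-sulfonatoaryl) and an N-(2,6-diethylphenyl) group), THF, −78 → 4 °C; then 5 (3 equiv), −78 → −30 °C; aq. KNaC4H4O6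
Reagents that add atoms: none
Why: The carbene passes from silver to copper and the alane reduces the divalent copper salt to the active monovalent copper–carbene complex; the alkenyl group moves from aluminium to copper, the enone binds as a π-complex, and reductive elimination from a trivalent copper intermediate forms C9–C10 and leaves the aluminium enolate 7, regiodefined at C5. The closest known reaction type is the carbene–copper-catalysed enantioselective conjugate addition of alkenylaluminium reagents to β-substituted cyclic enones, combined with aldol trapping of the aluminium enolate. No ring closes in this step. C10 is controlled by the chiral carbene ligand, which selects the enone face. C5 is relayed from C10: the aluminium-bound aldehyde attacks C5 axially through a chair-like transition state with the flat alkenyl group axial and anti to it, because the other arrangement puts the incoming aldehyde gauche to the larger group; C6 thus ends trans to C9 and cis to the C10 methyl. C6 follows from the closed six-membered transition state of the ring-locked E-enolate (anti aldol, 6S), and its configuration is lost later at the ketone stage. The step needs 1,4- over 1,2-addition (secured by copper), transfer of the sp2 group instead of isobutyl (alkenyl transfers faster from aluminium), and trapping without isomerising the β,γ-unsaturated aldehyde (the aluminium enolate is weakly basic and the temperature is low).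

Step 5
Reactants: 8 (2S,3S)-2-[(1S)-1-hydroxy-3-methylbut-3-en-1-yl]-3-methyl-3-(4-{[tri(propan-2-yl)silyl]oxy}but-1-en-2-yl)cyclohexan-1-one
Product: 9 (2S,3S)-2-[(1S)-1-{[tert-butyl(dimethyl)silyl]oxy}-3-methylbut-3-en-1-yl]-3-methyl-3-(4-{[tri(propan-2-yl)silyl]oxy}but-1-en-2-yl)cyclohexan-1-one
Conditions: t-BuMe2SiOTf (1.2 equiv), 2,6-lutidine, CH2Cl2, −78 °C
Reagents that add atoms: tert-butyldimethylsilyl trifluoromethanesulfonate, CC(C)(C)[Si](C)(C)OS(=O)(=O)C(F)(F)F
Why: Silyl triflate with a hindered base silylates the secondary alcohol at low temperature without enolising the ketone. Capping O6 blocks retro-aldol cleavage and elimination in the following steps.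

Step 6
Reactants: 9 (2S,3S)-2-[(1S)-1-{[tert-butyl(dimethyl)silyl]oxy}-3-methylbut-3-en-1-yl]-3-methyl-3-(4-{[tri(propan-2-yl)silyl]oxy}but-1-en-2-yl)cyclohexan-1-one
Product: 10 (5S,6S,10S)-6α-(tert-butyldimethylsilyloxy)-12-(triisopropylsilyloxy)-13,14,15,16,18,19-hexanorlabd-8-en-4-one (trans-fused; 5α-H, 10β-methyl)
Conditions: second-generation Hoveyda–Grubbs catalyst (H2IMes)Cl2Ru=CH(2-i-PrO-C6H4) (10 mol %), toluene, 90 °C, argon sparge
Reagents that add atoms: none
Why: Ring-closing olefin metathesis. The ruthenium alkylidene forms on the less hindered methallyl unit and closes onto the C9 alkene, which is held nearby on the adjacent trans-diequatorial position of ring A. Loss of the volatile alkene drives formation of the six-membered ring B with the tetrasubstituted C8=C9 bond.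

Step 7
Reactants: 10 (5S,6S,10S)-6α-(tert-butyldimethylsilyloxy)-12-(triisopropylsilyloxy)-13,14,15,16,18,19-hexanorlabd-8-en-4-one
Product: 11 (5S,6S,10S)-6α-(tert-butyldimethylsilyloxy)-12-(triisopropylsilyloxy)-13,14,15,16,19-pentanorlabda-4(18),8-diene (4-methylidene compound)
Conditions: Cp2TiMe2, toluene, 70 °C, dark
Reagents that add atoms: dimethyltitanocene, [CH3-].[CH3-].[Ti+4].c1cc[cH-]c1.c1cc[cH-]c1
Why: Titanium methylidene olefination (Petasis methylenation). The reagent is not basic, so C5 beside the carbonyl is not epimerised and the β-silyloxy group is not eliminated, and it tolerates hindered ketones.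

Step 8
Reactants: 11 (5S,6S,10S)-6α-(tert-butyldimethylsilyloxy)-12-(triisopropylsilyloxy)-13,14,15,16,19-pentanorlabda-4(18),8-diene
Product: 12 (5S,6S,10S)-6α-(tert-butyldimethylsilyloxy)-12-(triisopropylsilyloxy)-18,19-cyclo-13,14,15,16-tetranorlabd-8-ene (spirocyclopropane at C4)
Conditions: Et2Zn, CH2I2 (1.5 equiv carbenoid), CH2Cl2, 0 °C → rt
Reagents that add atoms: diiodomethane, ICI
Why: Simmons–Smith cyclopropanation in the Furukawa variant. The exposed exocyclic 1,1-disubstituted alkene should react faster than the tetrasubstituted C8=C9 alkene, which is shielded by quaternary C10, provided the carbenoid is limited.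

Step 9
Reactants: 12 (5S,6S,10S)-6α-(tert-butyldimethylsilyloxy)-12-(triisopropylsilyloxy)-18,19-cyclo-13,14,15,16-tetranorlabd-8-ene
Product: 13 (5S,6S,10S)-6α-(tert-butyldimethylsilyloxy)-12-(triisopropylsilyloxy)-13,14,15,16-tetranorlabd-8-ene
Conditions: H2 (1 atm), PtO2, AcOH, rt
Reagents that add atoms: none
Why: Hydrogenolysis of a spirocyclopropane over platinum cleaves the least substituted CH2–CH2 bond and leaves two methyl groups on C4. The tetrasubstituted alkene is too hindered to be hydrogenated, and neither silyl group has an arene.

Step 10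
Reactants: 13 (5S,6S,10S)-6α-(tert-butyldimethylsilyloxy)-12-(triisopropylsilyloxy)-13,14,15,16-tetranorlabd-8-ene
Product: 14 (5S,6S,10S)-13,14,15,16-tetranorlabd-8-ene-6α,12-diol
Conditions: Bu4NF, THF, 50 °C
Reagents that add atoms: none
Why: Fluoride cleaves both silyl ethers in one operation; nothing else in the molecule is base- or fluoride-sensitive.

Step 11
Reactants: 14 (5S,6S,10S)-13,14,15,16-tetranorlabd-8-ene-6α,12-diol
Product: 15 (5S,6S,10S)-12-iodo-13,14,15,16-tetranorlabd-8-en-6α-ol
Conditions: I2, PPh3, imidazole, CH2Cl2, 0 °C
Reagents that add atoms: iodine, II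
Why: Appel-type iodination through an alkoxyphosphonium ion and SN2 displacement. Only the primary C12 hydroxyl reacts, because the C6 hydroxyl is flanked by C5 and the C4 methyls.

Step 12
Reactants: 15 (5S,6S,10S)-12-iodo-13,14,15,16-tetranorlabd-8-en-6α-ol
Product: 16 (5S,10S)-12-iodo-13,14,15,16-tetranorlabd-8-en-6-one
Conditions: Dess–Martin periodinane, NaHCO3, CH2Cl2, 0 °C → rt
Reagents that add atoms: none
Why: Dess–Martin oxidation tolerates the alkyl iodide, and the buffer keeps the β,γ-alkene in place. C5 is now α to a carbonyl, but the 5α-hydrogen (trans-fused) form is the stable one.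

Step 13
Reactants: 17 but-2-yn-1-ol
Product: 18 (2Z)-3-iodobut-2-en-1-ol
Conditions: NaAlH2(OCH2CH2OMe)2, Et2O, 0 °C → rt; then I2, THF, −78 °C
Reagents that add atoms: iodine, II
Why: Alkoxide-directed trans-hydroalumination of a propargylic alcohol delivers hydride to C2 and forms a cyclic alkenylaluminate with aluminium on C3 cis to the CH2O group. Iodinolysis with retention gives the Z-vinyl iodide.

Step 14
Reactants: 18 (2Z)-3-iodobut-2-en-1-ol
Product: 19 tert-butyl{[(2Z)-3-iodobut-2-en-1-yl]oxy}dimethylsilane
Conditions: t-BuMe2SiCl, imidazole, CH2Cl2, rt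
Reagents that add atoms: tert-butyldimethylsilyl chloride, CC(C)(C)[Si](C)(C)Cl
Why: Standard silylation. It removes the acidic hydroxyl that would quench the organozinc reagent in the next step.

Step 15
Reactants: 16 (5S,10S)-12-iodo-13,14,15,16-tetranorlabd-8-en-6-one; 19 tert-butyl{[(2Z)-3-iodobut-2-en-1-yl]oxy}dimethylsilane
Product: 21 (5S,10S,13Z)-15-(tert-butyldimethylsilyloxy)labda-8,13-dien-6-one, via alkylzinc iodide 20 (not isolated)
Conditions: Zn dust (activated), LiCl, THF, 35 °C; then 19, PdCl2(dppf) (5 mol %), THF, 40 °C
Reagents that add atoms: none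
Why: Negishi coupling. Zinc inserts into the primary C–I bond and the resulting alkylzinc tolerates the ketone; zerovalent palladium adds to the vinyl iodide with retention, and transmetalation and reductive elimination form C12–C13 with the Z geometry intact. The wide-bite-angle diphosphine suppresses β-hydride elimination.

Step 16
Reactants: 21 (5S,10S,13Z)-15-(tert-butyldimethylsilyloxy)labda-8,13-dien-6-one
Product: 22 (5S,7S,10S,13Z)-7α-hydroxy-15-(tert-butyldimethylsilyloxy)labda-8,13-dien-6-one
Conditions: KN(SiMe3)2, THF, −78 °C; 3-phenyl-2-(phenylsulfonyl)oxaziridine, −78 °C; AcOH quench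
Reagents that add atoms: 3-phenyl-2-(phenylsulfonyl)oxaziridine, O=S(=O)(c1ccccc1)N1OC1c1ccccc1
Why: Kinetic deprotonation occurs at C7, which is α to the carbonyl and allylic, and not at C5, which lies between two quaternary carbons. The dienolate attacks the oxaziridine oxygen through its α-carbon C7 (Davis hydroxylation) from the α-face, opposite the axial methyls on C4 and C10, giving the 7α-alcohol. The acidic quench prevents the α-ketol from rearranging or epimerising.

Step 17
Reactants: 22 (5S,7S,10S,13Z)-7α-hydroxy-15-(tert-butyldimethylsilyloxy)labda-8,13-dien-6-one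
Product: 23 (5S,6S,7S,10S,13Z)-15-(tert-butyldimethylsilyloxy)labda-8,13-diene-6β,7α-diol
Conditions: Me4NBH(OAc)3, MeCN/AcOH, −30 → −20 °C
Reagents that add atoms: none
Why: Hydroxyl-directed triacetoxyborohydride reduction. The 7α-hydroxyl exchanges onto boron and hydride is delivered internally to the α-face of C6, which is also the open face because the β-face is blocked by the syn-axial methyls on C4 and C10. The result is the 6β-alcohol trans to O7, and the acidic medium suppresses ketol rearrangement.

Step 18
Reactants: 23 (5S,6S,7S,10S,13Z)-15-(tert-butyldimethylsilyloxy)labda-8,13-diene-6β,7α-diol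
Product: 24 (5S,6S,7S,10S,13Z)-15-(tert-butyldimethylsilyloxy)-7α-(triethylsilyloxy)labda-8,13-dien-6β-ol
Conditions: Et3SiCl (1.1 equiv), imidazole, DMF, 0 °C
Reagents that add atoms: chlorotriethylsilane, CC[Si](Cl)(CC)CC
Why: Silylation selects the allylic 7α-hydroxyl, because the 6β-hydroxyl is shielded by two syn-axial methyl groups. The trans-diaxial geometry rules out silyl migration.

Step 19
Reactants: 24 (5S,6S,7S,10S,13Z)-15-(tert-butyldimethylsilyloxy)-7α-(triethylsilyloxy)labda-8,13-dien-6β-ol
Product: 25 (5S,6S,7S,10S,13Z)-15-(tert-butyldimethylsilyloxy)-7α-(triethylsilyloxy)labda-8,13-dien-6β-yl acetate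
Conditions: Ac2O, DMAP, Et3N, CH2Cl2, 40 °C
Reagents that add atoms: acetic anhydride, CC(=O)OC(C)=O
Why: DMAP-catalysed acylation through the N-acetylpyridinium ion is the standard answer to a hindered axial secondary alcohol. The neighbouring silyloxy group is anti-periplanar and points to the other face, so it adds little hindrance.

Step 20
Reactants: 25 (5S,6S,7S,10S,13Z)-15-(tert-butyldimethylsilyloxy)-7α-(triethylsilyloxy)labda-8,13-dien-6β-yl acetate
Product: 26 (5S,6S,7S,10S,13Z)-7α,15-dihydroxylabda-8,13-dien-6β-yl acetate (CNP0183298.2)
Conditions: HF·pyridine, pyridine, THF, 0 °C → rt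
Reagents that add atoms: none
Why: Buffered hydrogen fluoride cleaves both silyl ethers without base, so the acetate is neither hydrolysed nor moved. The trans-diaxial relation of O6 and O7 also prevents acyl migration.

## Compound list

1 | but-3-yn-1-ol | C#CCCO | starting material
2 | (but-3-yn-1-yloxy)tri(propan-2-yl)silane | C#CCCO[Si](C(C)C)(C(C)C)C(C)C | intermediate
3 | bis(2-methylpropyl)[4-{[tri(propan-2-yl)silyl]oxy}but-1-en-2-yl]alumane | C=C([Al](CC(C)C)CC(C)C)CCO[Si](C(C)C)(C(C)C)C(C)C | intermediate
4 | 3-methylbut-3-en-1-ol | CC(=C)CCO | starting material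
5 | 3-methylbut-3-enal | CC(=C)CC=O | intermediate
6 | 3-methylcyclohex-2-en-1-one | CC1=CC(=O)CCC1 | starting material
7 | {[(3S)-3-methyl-3-(4-{[tri(propan-2-yl)silyl]oxy}but-1-en-2-yl)cyclohex-1-en-1-yl]oxy}bis(2-methylpropyl)alumane (aluminium enolate, not isolated) | C=C(CCO[Si](C(C)C)(C(C)C)C(C)C)[C@@]1(C)CCCC(O[Al](CC(C)C)CC(C)C)=C1 | intermediate
8 | (2S,3S)-2-[(1S)-1-hydroxy-3-methylbut-3-en-1-yl]-3-methyl-3-(4-{[tri(propan-2-yl)silyl]oxy}but-1-en-2-yl)cyclohexan-1-one | C=C(C)C[C@H](O)[C@H]1C(=O)CCC[C@]1(C)C(=C)CCO[Si](C(C)C)(C(C)C)C(C)C | intermediate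
9 | (2S,3S)-2-[(1S)-1-{[tert-butyl(dimethyl)silyl]oxy}-3-methylbut-3-en-1-yl]-3-methyl-3-(4-{[tri(propan-2-yl)silyl]oxy}but-1-en-2-yl)cyclohexan-1-one | C=C(C)C[C@H](O[Si](C)(C)C(C)(C)C)[C@H]1C(=O)CCC[C@]1(C)C(=C)CCO[Si](C(C)C)(C(C)C)C(C)C | intermediate
10 | (5S,6S,10S)-6α-(tert-butyldimethylsilyloxy)-12-(triisopropylsilyloxy)-13,14,15,16,18,19-hexanorlabd-8-en-4-one | CC(C)(C)[Si](C)(C)O[C@H]1CC(C)=C(CCO[Si](C(C)C)(C(C)C)C(C)C)[C@@]2(C)CCCC(=O)[C@H]12 | intermediate
11 | (5S,6S,10S)-6α-(tert-butyldimethylsilyloxy)-12-(triisopropylsilyloxy)-13,14,15,16,19-pentanorlabda-4(18),8-diene | CC(C)(C)[Si](C)(C)O[C@H]1CC(C)=C(CCO[Si](C(C)C)(C(C)C)C(C)C)[C@@]2(C)CCCC(=C)[C@H]12 | intermediate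
12 | (5S,6S,10S)-6α-(tert-butyldimethylsilyloxy)-12-(triisopropylsilyloxy)-18,19-cyclo-13,14,15,16-tetranorlabd-8-ene | CC(C)(C)[Si](C)(C)O[C@H]1CC(C)=C(CCO[Si](C(C)C)(C(C)C)C(C)C)[C@@]2(C)CCCC3(CC3)[C@H]12 | intermediate
13 | (5S,6S,10S)-6α-(tert-butyldimethylsilyloxy)-12-(triisopropylsilyloxy)-13,14,15,16-tetranorlabd-8-ene | CC(C)(C)[Si](C)(C)O[C@H]1CC(C)=C(CCO[Si](C(C)C)(C(C)C)C(C)C)[C@@]2(C)CCCC(C)(C)[C@H]12 | intermediate
14 | (5S,6S,10S)-13,14,15,16-tetranorlabd-8-ene-6α,12-diol | O[C@H]1CC(C)=C(CCO)[C@@]2(C)CCCC(C)(C)[C@H]12 | intermediate
15 | (5S,6S,10S)-12-iodo-13,14,15,16-tetranorlabd-8-en-6α-ol | O[C@H]1CC(C)=C(CCI)[C@@]2(C)CCCC(C)(C)[C@H]12 | intermediate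
16 | (5S,10S)-12-iodo-13,14,15,16-tetranorlabd-8-en-6-one | O=C1CC(C)=C(CCI)[C@@]2(C)CCCC(C)(C)[C@H]12 | intermediate
17 | but-2-yn-1-ol | CC#CCO | starting material
18 | (2Z)-3-iodobut-2-en-1-ol | C/C(I)=C/CO | intermediate
19 | tert-butyl{[(2Z)-3-iodobut-2-en-1-yl]oxy}dimethylsilane | C/C(I)=C/CO[Si](C)(C)C(C)(C)C | intermediate
20 | [(5S,10S)-6-oxo-13,14,15,16-tetranorlabd-8-en-12-yl]zinc iodide (not isolated) | O=C1CC(C)=C(CC[Zn]I)[C@@]2(C)CCCC(C)(C)[C@H]12 | intermediate
21 | (5S,10S,13Z)-15-(tert-butyldimethylsilyloxy)labda-8,13-dien-6-one | O=C1CC(C)=C(CC/C(C)=C\CO[Si](C)(C)C(C)(C)C)[C@@]2(C)CCCC(C)(C)[C@H]12 | intermediate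
22 | (5S,7S,10S,13Z)-7α-hydroxy-15-(tert-butyldimethylsilyloxy)labda-8,13-dien-6-one | O=C1[C@@H](O)C(C)=C(CC/C(C)=C\CO[Si](C)(C)C(C)(C)C)[C@@]2(C)CCCC(C)(C)[C@H]12 | intermediate
23 | (5S,6S,7S,10S,13Z)-15-(tert-butyldimethylsilyloxy)labda-8,13-diene-6β,7α-diol | O[C@@H]1[C@@H](O)C(C)=C(CC/C(C)=C\CO[Si](C)(C)C(C)(C)C)[C@@]2(C)CCCC(C)(C)[C@H]12 | intermediate
24 | (5S,6S,7S,10S,13Z)-15-(tert-butyldimethylsilyloxy)-7α-(triethylsilyloxy)labda-8,13-dien-6β-ol | O[C@@H]1[C@@H](O[Si](CC)(CC)CC)C(C)=C(CC/C(C)=C\CO[Si](C)(C)C(C)(C)C)[C@@]2(C)CCCC(C)(C)[C@H]12 | intermediate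
25 | (5S,6S,7S,10S,13Z)-15-(tert-butyldimethylsilyloxy)-7α-(triethylsilyloxy)labda-8,13-dien-6β-yl acetate | CC(=O)O[C@@H]1[C@@H](O[Si](CC)(CC)CC)C(C)=C(CC/C(C)=C\CO[Si](C)(C)C(C)(C)C)[C@@]2(C)CCCC(C)(C)[C@H]12 | intermediate
26 | (5S,6S,7S,10S,13Z)-7α,15-dihydroxylabda-8,13-dien-6β-yl acetate (CNP0183298.2) | CC(=O)O[C@@H]1[C@@H](O)C(C)=C(CC/C(C)=C\CO)[C@@]2(C)CCCC(C)(C)[C@H]12 | target

## Step count and least certain steps

Total: 20 steps. Longest linear sequence: 17 steps (steps 1, 2, 4–12 and 15–20, from but-3-yn-1-ol). Steps 3, 13 and 14 prepare the two side fragments.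

**Step 4 (key step).**
- Most likely problem: incomplete facial control at C5, if the aldehyde also approaches syn to the alkenyl group. A second problem is loss of the trapping step. The β,γ-unsaturated aldehyde can isomerise into conjugation, or be consumed by residual Al–C or Al–H species, so that the enolate is simply protonated. Enantioface discrimination may also be lower for an α-branched alkenyl group than for simpler ones.
- Fallback: set out from enolate 7, generated as in step 4 from 6 and 3, and silylate it with Me3SiCl to the enol silane trimethyl{[(3S)-3-methyl-3-(4-{[tri(propan-2-yl)silyl]oxy}but-1-en-2-yl)cyclohex-1-en-1-yl]oxy}silane F1. This can be freed from aluminium residues. Cleavage with MeLi in THF regenerates the regiodefined lithium enolate, which is transmetalated with ZnCl2 and added to 5 at −78 °C. The fallback comes back at 8. Separating the two events lets the aldol be run with a clean, stoichiometric enolate and a different counter-ion.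
- A C5 epimer that survives should in addition be correctable at decalone 10, where C5–H is α to the C4 carbonyl and the trans-fused form is expected to be the more stable.

**Step 6 (ring-closing metathesis).**
- Most likely problem: after loading on the methallyl unit, the ruthenium alkylidene may fail to engage the neopentyl-type 1,1-disubstituted alkene at C9. Turnover then stalls, the catalyst decomposes, and ruthenium hydrides may migrate the alkenes.
- Fallback: a reductive carbonyl coupling in place of metathesis, setting out from 9.
  - NaBH4 in MeOH gives the C4 alcohol F2 (either C4 epimer serves).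
  - Et3SiCl and imidazole give the triethylsilyl ether F3.
  - Ozonolysis (O3, CH2Cl2, −78 °C; PPh3) of both alkenes gives the 8,9-diketone F4.
  - Low-valent titanium (TiCl3, Zn–Cu couple, DME, reflux, slow addition) closes ring B by McMurry coupling to the tetrasubstituted alkene F5.
  - Pyridinium p-toluenesulfonate in MeOH removes only the triethylsilyl group, giving alcohol F6.
  - Dess–Martin oxidation brings the sequence back to 10.

**Step 8 (with consequences for step 9).**
- Most likely problem: the carbenoid may also attack the electron-rich C8=C9 alkene. In the following hydrogenolysis, acid and platinum may move or saturate that alkene, or cleave a silyl ether by acetolysis.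
- Fallback: set out from 11 and hydromethylate the exocyclic alkene by hydrogen-atom transfer. Fe(acac)3 and PhSiH3 in THF/MeOH generate the tertiary C4 radical selectively from the 1,1-disubstituted alkene. A formaldehyde N-arylsulfonylhydrazone (taken here as the mesitylsulfonyl compound) captures it, giving the alkyl sulfonylhydrazide F7. Warming in MeOH at 60 °C expels sulfinate and nitrogen to leave the second methyl group. The fallback comes back at 13 and bypasses 12 and step 9.

**Step 16 (C7 hydroxylation).**
- Most likely problem: base-induced rearrangement of the α-ketol into the conjugated 6-hydroxy-7-oxo isomer, or epimerisation at C7, before the quench. The enolate may also add to the sulfonimine released by the oxidant.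
- Fallback: set out from 21. Trap the potassium dienolate with Et3SiCl (KN(SiMe3)2, THF, −78 °C) as the silyl dienol ether F8. Oxidise its enol ether double bond with dimethyldioxirane at −78 °C (Rubottom-type oxidation from the α-face, with silyl transfer), giving the 7α-triethylsilyloxy ketone F9, which cannot undergo ketol rearrangement. Reduction with NaBH4 from the open α-face comes back at 24. One equivalent of oxidant at low temperature is needed to spare the C13=C14 alkene.

**Step 19 (acetylation of the 6β-hydroxyl).**
- Most likely problem: slow acylation of the alcohol between two syn-axial methyl groups. Forcing conditions could then cause loss of the silyl group on O7 or elimination.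
- Fallback: set out from 23 and differentiate by hydrolysis rate instead of by protection. HF·pyridine gives the triol (5S,6S,7S,10S,13Z)-labda-8,13-diene-6β,7α,15-triol F10. Ac2O, DMAP and pyridine at 60 °C, with no silyl group left to protect, give the triacetate F11. K2CO3 in MeOH at 0 °C should remove the primary allylic and the secondary allylic acetates well before the buried 6β-acetate, and so comes back at 26.

## Further compounds

F1 | step 4 | trimethyl{[(3S)-3-methyl-3-(4-{[tri(propan-2-yl)silyl]oxy}but-1-en-2-yl)cyclohex-1-en-1-yl]oxy}silane | C=C(CCO[Si](C(C)C)(C(C)C)C(C)C)[C@@]1(C)CCCC(O[Si](C)(C)C)=C1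
F2 | step 6 | (2R,3S)-2-[(1S)-1-{[tert-butyl(dimethyl)silyl]oxy}-3-methylbut-3-en-1-yl]-3-methyl-3-(4-{[tri(propan-2-yl)silyl]oxy}but-1-en-2-yl)cyclohexan-1-ol (C1 of the ring unspecified) | C=C(C)C[C@H](O[Si](C)(C)C(C)(C)C)[C@H]1C(O)CCC[C@]1(C)C(=C)CCO[Si](C(C)C)(C(C)C)C(C)C
F3 | step 6 | triethylsilyl ether of F2 | C=C(C)C[C@H](O[Si](C)(C)C(C)(C)C)[C@H]1C(O[Si](CC)(CC)CC)CCC[C@]1(C)C(=C)CCO[Si](C(C)C)(C(C)C)C(C)C
F4 | step 6 | 8,9-diketone from ozonolysis of F3 (methyl ketone at C8, ketone at C9) | CC(=O)C[C@H](O[Si](C)(C)C(C)(C)C)[C@H]1C(O[Si](CC)(CC)CC)CCC[C@]1(C)C(=O)CCO[Si](C(C)C)(C(C)C)C(C)C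
F5 | step 6 | (5R,6S,10S)-6α-(tert-butyldimethylsilyloxy)-4-(triethylsilyloxy)-12-(triisopropylsilyloxy)-13,14,15,16,18,19-hexanorlabd-8-ene (C4 unspecified) | CC(C)(C)[Si](C)(C)O[C@H]1CC(C)=C(CCO[Si](C(C)C)(C(C)C)C(C)C)[C@@]2(C)CCCC(O[Si](CC)(CC)CC)[C@H]12
F6 | step 6 | (5R,6S,10S)-6α-(tert-butyldimethylsilyloxy)-12-(triisopropylsilyloxy)-13,14,15,16,18,19-hexanorlabd-8-en-4-ol (C4 unspecified) | CC(C)(C)[Si](C)(C)O[C@H]1CC(C)=C(CCO[Si](C(C)C)(C(C)C)C(C)C)[C@@]2(C)CCCC(O)[C@H]12
F7 | step 8 | N'-{[(5R,6S,10S)-6α-(tert-butyldimethylsilyloxy)-12-(triisopropylsilyloxy)-13,14,15,16,19-pentanorlabd-8-en-18-yl]}-2,4,6-trimethylbenzenesulfonohydrazide (C4 unspecified) | CC(C)(C)[Si](C)(C)O[C@H]1CC(C)=C(CCO[Si](C(C)C)(C(C)C)C(C)C)[C@@]2(C)CCCC(C)(CNNS(=O)(=O)c3c(C)cc(C)cc3C)[C@H]12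
F8 | step 16 | (5S,10S,13Z)-15-(tert-butyldimethylsilyloxy)-6-(triethylsilyloxy)labda-6,8,13-triene | CC[Si](CC)(CC)OC1=CC(C)=C(CC/C(C)=C\CO[Si](C)(C)C(C)(C)C)[C@@]2(C)CCCC(C)(C)[C@H]12
F9 | step 16 | (5S,7S,10S,13Z)-15-(tert-butyldimethylsilyloxy)-7α-(triethylsilyloxy)labda-8,13-dien-6-one | O=C1[C@@H](O[Si](CC)(CC)CC)C(C)=C(CC/C(C)=C\CO[Si](C)(C)C(C)(C)C)[C@@]2(C)CCCC(C)(C)[C@H]12
F10 | step 19 | (5S,6S,7S,10S,13Z)-labda-8,13-diene-6β,7α,15-triol | O[C@@H]1[C@@H](O)C(C)=C(CC/C(C)=C\CO)[C@@]2(C)CCCC(C)(C)[C@H]12
F11 | step 19 | (5S,6S,7S,10S,13Z)-labda-8,13-diene-6β,7α,15-triyl triacetate | CC(=O)O[C@@H]1[C@@H](OC(C)=O)C(C)=C(CC/C(C)=C\COC(C)=O)[C@@]2(C)CCCC(C)(C)[C@H]12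
A1 | alternative 1 | trans-hydrindene with C7=C9 alkene, 6β-silyloxy group and silyl alkyne side chain | CC(C)(C)[Si](C)(C)O[C@@H]1C=C(CCC#C[Si](C(C)C)(C(C)C)C(C)C)[C@@]2(C)CCCC(C)(C)[C@H]12
A2 | alternative 1 | 8-bromo-6β-silyloxy-7α-hydroxy decalin with C8=C9 alkene | CC(C)(C)[Si](C)(C)O[C@@H]1[C@@H](O)C(Br)=C(CCC#C[Si](C(C)C)(C(C)C)C(C)C)[C@@]2(C)CCCC(C)(C)[C@H]12
A3 | alternative 2 | hexasubstituted phenol with allylic carbonate tether on C5 | COc1c(O)c(C)c(CC/C(C)=C\CO[Si](C)(C)C(C)(C)C)c(C)c1C(C)(C)/C=C/COC(=O)OC
A4 | alternative 2 | 6-methoxylabda-2,5,8,13Z-tetraen-7-one 15-silyl ether | COC1=C2C(C)(C)C=CC[C@]2(C)C(CC/C(C)=C\CO[Si](C)(C)C(C)(C)C)=C(C)C1=O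
A5 | alternative 3 | tert-butyldimethyl{[1-(2,6,6-trimethylcyclohex-1-en-1-yl)ethenyl]oxy}silane | C=C(O[Si](C)(C)C(C)(C)C)C1=C(C)CCCC1(C)C
A6 | alternative 3 | but-2-ynal | CC#CC=O
A7 | alternative 3 | bicyclic 1,4-cyclohexadiene with C6 silyl enol ether, C8=C9 alkene and C11 aldehyde | CC(C)(C)[Si](C)(C)OC1=C2C(C)(C)CCC[C@]2(C)C(C=O)=C(C)C1
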